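**Plan**
1. Retrosynthesis: the six benzyl ethers come off last. Next the C–C bond between the benzylic CH2 on C-6 of ring B and the neighbouring O-acylated carbinol carbon is cut. Then the two aryl ester C(=O)–O bonds (rings A and B to the 3-oxybutanoates), the aliphatic ester to the ring C alcohol and the aryl–CH2 bond of ring C are cut.
2. Enabling feature: that carbinol carbon is an acetaldehyde carbon carrying an acyloxy oxygen. It can therefore be made as a 1-bromoethyl ester (acyl bromide + acetaldehyde) and turned into a planar α-acyloxy radical. The ring B CH2 lies ortho to the ring B ester carbonyl (the orsellinate methyl position) and can be carried as a benzylic zinc bromide.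
3. Forward: the chain is built from both ends. Fragment 2 is the ring A ester of the hydroxybutanoate, as its 1-bromoethyl ester. Fragment 1 is ring C alcohol → hydroxybutanoate → ring B benzoate bearing CH2ZnBr. They are joined in the middle by a nickel-catalysed enantioconvergent alkyl–alkyl coupling, then hydrogenolysis. No ring is formed; all three arenes are bought.
4. Stereochemistry: the ring C carbinol comes from (R)-propylene oxide. Both 3-oxybutanoate centres come from (S)-3-hydroxybutanoates (bought tert-butyl ester; Noyori hydrogenation with (S)-BINAP), inverted to R in Mitsunobu esterifications. The ring B carbinol (R) is set by the chiral nickel catalyst in the coupling.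

Key step: step 15

Remark: it is assumed that the catalyst made from NiBr2·glyme and (S,S)-iPr-pybox induces with a benzylic zinc partner in the same sense as with alkyl partners and so gives the (R)-ester; a model coupling of benzylzinc bromide with 1-bromoethyl benzoate should confirm this, and the (R,R)-ligand would be used if it shows the opposite sense.

**Route**

Step 1
Reactants: 1 methyl 2,4-dihydroxy-6-methylbenzoate (methyl orsellinate)
Product: 2 methyl 2,4-bis(benzyloxy)-6-methylbenzoate
Conditions: BnBr (2.5 equiv), K2CO3, DMF, 60 °C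
Reagents that add atoms: benzyl bromide, BrCc1ccccc1
Why: Williamson ether synthesis; warm DMF also alkylates the hydrogen-bonded ortho phenol.

Step 2
Reactants: 2 methyl 2,4-bis(benzyloxy)-6-methylbenzoate
Product: 3 2,4-bis(benzyloxy)-6-methylbenzoic acid
Conditions: KOH, DMSO/H2O, 90 °C; then 1 M HCl
Reagents that add atoms: potassium hydroxide, [K+].[OH-]
Why: Saponification of the hindered methyl ester under forcing conditions, to which the benzyl ethers are inert.

Step 3
Reactants: 3 2,4-bis(benzyloxy)-6-methylbenzoic acid; 4 tert-butyl (S)-3-hydroxybutanoate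
Product: 5 tert-butyl (R)-3-{[2,4-bis(benzyloxy)-6-methylbenzoyl]oxy}butanoate
Conditions: PPh3, DIAD, toluene, 0 °C → rt
Reagents that add atoms: none
Why: Mitsunobu esterification, the usual way to esterify 2,6-disubstituted benzoic acids; the carboxylate displaces the oxyphosphonium group in an SN2 step, so the (S)-carbinol becomes the (R)-ester.

Step 4
Reactants: 5 tert-butyl (R)-3-{[2,4-bis(benzyloxy)-6-methylbenzoyl]oxy}butanoate
Product: 6 (R)-3-{[2,4-bis(benzyloxy)-6-methylbenzoyl]oxy}butanoic acid
Conditions: 85 % aq. H3PO4, toluene, 40 °C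
Reagents that add atoms: none
Why: Acid-catalysed alkyl–oxygen cleavage of the tert-butyl ester; the aqueous acid traps the tert-butyl cation as the alcohol and so should keep it off the electron-rich ring A, and it avoids base, which would eliminate the 3-acyloxy group.

Step 5
Reactants: 7 1,3-bis(benzyloxy)-5-bromobenzene; 8 (R)-propylene oxide
Product: 10 (R)-1-[3,5-bis(benzyloxy)phenyl]propan-2-ol, via arylmagnesium bromide 9 (not isolated)
Conditions: Mg, I2 (cat.), THF, reflux; then CuI (10 mol %), 8, −30 → 0 °C; then 1 M HCl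
Reagents that add atoms: none
Why: Copper-catalysed Grignard opening of the epoxide at its CH2 terminus; the stereocentre of (R)-propylene oxide is not touched and becomes the (R)-carbinol.

Step 6
Reactants: 10 (R)-1-[3,5-bis(benzyloxy)phenyl]propan-2-ol; 11 2,2,6-trimethyl-4H-1,3-dioxin-4-one
Product: 12 (R)-1-[3,5-bis(benzyloxy)phenyl]propan-2-yl 3-oxobutanoate
Conditions: toluene, 110 °C (acetone distilled off)
Reagents that add atoms: none
Why: Thermal retro-[4+2] cleavage of the dioxinone gives acetylketene, which the alcohol traps (neutral acetoacetylation).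

Step 7
Reactants: 12 (R)-1-[3,5-bis(benzyloxy)phenyl]propan-2-yl 3-oxobutanoate
Product: 13 (R)-1-[3,5-bis(benzyloxy)phenyl]propan-2-yl (S)-3-hydroxybutanoate
Conditions: H2 (50 atm), RuCl2[(S)-BINAP] (1 mol %), EtOH/CH2Cl2, 50 °C
Reagents that add atoms: none
Why: Noyori asymmetric hydrogenation of a β-keto ester; RuCl2[(S)-BINAP] should give the (S)-alcohol by catalyst control and does not cleave benzyl ethers.

Step 8
Reactants: 14 [3,5-bis(benzyloxy)phenyl]methanol
Product: 15 [3,5-bis(benzyloxy)-2-bromophenyl]methanol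
Conditions: NBS, MeCN, 0 °C
Reagents that add atoms: N-bromosuccinimide, O=C1CCC(=O)N1Br
Why: Electrophilic aromatic bromination; C-2 (between CH2OH and one benzyloxy group) is activated by both ether groups and is less hindered than C-4 between them, as in the 3,5-dialkoxybenzyl alcohol series.

Step 9
Reactants: 15 [3,5-bis(benzyloxy)-2-bromophenyl]methanol
Product: 16 {[3,5-bis(benzyloxy)-2-bromophenyl]methoxy}(tert-butyl)dimethylsilane
Conditions: TBSCl, imidazole, DMF, rt
Reagents that add atoms: tert-butyldimethylsilyl chloride, CC(C)(C)[Si](C)(C)Cl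
Why: Standard silylation; the silyl ether keeps the benzylic oxygen from closing a phthalide once the carboxyl group is in place.

Step 10
Reactants: 16 {[3,5-bis(benzyloxy)-2-bromophenyl]methoxy}(tert-butyl)dimethylsilane
Product: 18 2,4-bis(benzyloxy)-6-{[(tert-butyldimethylsilyl)oxy]methyl}benzoic acid, via aryllithium 17 (not isolated)
Conditions: n-BuLi, THF, −78 °C; CO2; then cold 1 M HCl to pH 3
Reagents that add atoms: carbon dioxide, O=C=O
Why: Bromine–lithium exchange then carboxylation; the bromine introduced in step 8 determines the position of the carboxyl group, between the CH2O carbon and a benzyloxy group.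

Step 11
Reactants: 18 2,4-bis(benzyloxy)-6-{[(tert-butyldimethylsilyl)oxy]methyl}benzoic acid; 13 (R)-1-[3,5-bis(benzyloxy)phenyl]propan-2-yl (S)-3-hydroxybutanoate
Product: 19 (R)-4-{[(R)-1-(3,5-bis(benzyloxy)phenyl)propan-2-yl]oxy}-4-oxobutan-2-yl 2,4-bis(benzyloxy)-6-{[(tert-butyldimethylsilyl)oxy]methyl}benzoate
Conditions: PPh3, DIAD, toluene, 0 °C → rt
Reagents that add atoms: none
Why: Mitsunobu esterification of the hindered benzoic acid with SN2 inversion, (S)-carbinol to (R)-ester; the silyl ether and the other ester are inert.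

Step 12
Reactants: 19 (R)-4-{[(R)-1-(3,5-bis(benzyloxy)phenyl)propan-2-yl]oxy}-4-oxobutan-2-yl 2,4-bis(benzyloxy)-6-{[(tert-butyldimethylsilyl)oxy]methyl}benzoate (silyl ether of fragment 1)
Product: 20 (R)-4-{[(R)-1-(3,5-bis(benzyloxy)phenyl)propan-2-yl]oxy}-4-oxobutan-2-yl 2,4-bis(benzyloxy)-6-(bromomethyl)benzoate
Conditions: Ph3PBr2, CH2Cl2, 0 °C → rt
Reagents that add atoms: dibromotriphenylphosphorane, BrP(Br)(c1ccccc1)(c1ccccc1)c1ccccc1
Why: Known direct conversion of a silyl ether into a bromide through an oxyphosphonium ion (Appel-type); no free alkoxide is formed, so the ester should not close to the phthalide.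

Step 13
Reactants: 20 (R)-4-{[(R)-1-(3,5-bis(benzyloxy)phenyl)propan-2-yl]oxy}-4-oxobutan-2-yl 2,4-bis(benzyloxy)-6-(bromomethyl)benzoate (benzylic bromide of fragment 1)
Product: 21 benzylic zinc bromide of fragment 1 (20 with ZnBr in place of Br; THF solution, titrated and used directly)
Conditions: Zn dust (activated with BrCH2CH2Br and Me3SiCl), THF, 0–5 °C, slow addition
Reagents that add atoms: zinc, [Zn]
Why: Direct zinc insertion into a benzylic bromide; cold slow addition suppresses Wurtz coupling, and the benzylic zinc reagent tolerates esters and does not cause β-elimination.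

Step 14
Reactants: 6 (R)-3-{[2,4-bis(benzyloxy)-6-methylbenzoyl]oxy}butanoic acid; 22 acetaldehyde
Product: 24 1-bromoethyl (R)-3-{[2,4-bis(benzyloxy)-6-methylbenzoyl]oxy}butanoate (both epimers at the CHBr carbon; used crude at once), via acyl bromide 23 (not isolated)
Conditions: (COBr)2, DMF (cat.), CH2Cl2, 0 °C → rt, evaporate; then CH3CHO, ZnBr2 (2 mol %), CH2Cl2, −20 °C → rt
Reagents that add atoms: oxalyl bromide, O=C(Br)C(=O)Br
Why: Acyl bromide formation, then the known addition of an acyl bromide across the aldehyde carbonyl to give the 1-bromoalkyl ester; no base is present, so the 3-acyloxy group stays.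

Step 15
Reactants: 24 1-bromoethyl (R)-3-{[2,4-bis(benzyloxy)-6-methylbenzoyl]oxy}butanoate (fragment 2); 21 benzylic zinc bromide of fragment 1
Product: 25 hexa-O-benzyl hansforester A
Conditions: NiBr2·glyme (10 mol %), (S,S)-iPr-pybox (12 mol %), THF/DMA, −20 °C
Reagents that add atoms: none
Why: Proposed new method: a monovalent nickel species bearing the pybox ligand abstracts bromine from either epimer of 24 to give one planar α-acyloxyethyl radical stabilised by the ester oxygen, the benzyl group of 21 passes from zinc to divalent nickel, the radical is captured to a trivalent nickel dialkyl, and reductive elimination forms the benzylic CH2–CH(O) bond. The closest known reaction types are the nickel-catalysed enantioconvergent alkyl–alkyl couplings of racemic 1-bromoalkyl esters with alkylnickel species made from olefins and hydrosilanes, and the enantioconvergent Negishi couplings of racemic α-phthalimidoalkyl chlorides with alkylzinc halides; new here is a benzylic zinc halide as partner. No ring is closed. The new stereocentre (R, the carbinol carbon of the ring B side chain) is set by the chiral ligand at the radical-capture and reductive-elimination stage (catalyst control, stereoconvergent), and the three existing stereocentres are remote and untouched. The step needs cross- over homo-coupling and C–Br activation without attack on the four esters: only 24 has a weak α-oxygenated C–Br bond, its ester carbonyl can bind nickel, and the zinc reagent is too mild to add to esters or to cause β-elimination. An uncatalysed, zinc-halide-promoted substitution would give both epimers, so the coupling is run cold in THF/DMA.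

Step 16
Reactants: 25 hexa-O-benzyl hansforester A
Product: 26 hansforester A
Conditions: H2 (1 atm), 10 % Pd/C, EtOAc/THF, rt
Reagents that add atoms: none
Why: Hydrogenolysis of six aryl benzyl ethers; the four esters and the homobenzylic C–O bonds are stable and no stereocentre is benzylic.

**Compound list**
1 | methyl 2,4-dihydroxy-6-methylbenzoate (methyl orsellinate) | COC(=O)c1c(C)cc(O)cc1O | starting material
2 | methyl 2,4-bis(benzyloxy)-6-methylbenzoate | COC(=O)c1c(C)cc(OCc2ccccc2)cc1OCc1ccccc1 | intermediate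
3 | 2,4-bis(benzyloxy)-6-methylbenzoic acid | Cc1cc(OCc2ccccc2)cc(OCc2ccccc2)c1C(=O)O | intermediate
4 | tert-butyl (S)-3-hydroxybutanoate | C[C@H](O)CC(=O)OC(C)(C)C | starting material
5 | tert-butyl (R)-3-{[2,4-bis(benzyloxy)-6-methylbenzoyl]oxy}butanoate | Cc1cc(OCc2ccccc2)cc(OCc2ccccc2)c1C(=O)O[C@H](C)CC(=O)OC(C)(C)C | intermediate
6 | (R)-3-{[2,4-bis(benzyloxy)-6-methylbenzoyl]oxy}butanoic acid | Cc1cc(OCc2ccccc2)cc(OCc2ccccc2)c1C(=O)O[C@H](C)CC(=O)O | intermediate
7 | 1,3-bis(benzyloxy)-5-bromobenzene | Brc1cc(OCc2ccccc2)cc(OCc2ccccc2)c1 | starting material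
8 | (R)-propylene oxide | C[C@@H]1CO1 | starting material
9 | 3,5-bis(benzyloxy)phenylmagnesium bromide | Br[Mg]c1cc(OCc2ccccc2)cc(OCc2ccccc2)c1 | intermediate
10 | (R)-1-[3,5-bis(benzyloxy)phenyl]propan-2-ol | C[C@@H](O)Cc1cc(OCc2ccccc2)cc(OCc2ccccc2)c1 | intermediate
11 | 2,2,6-trimethyl-4H-1,3-dioxin-4-one | CC1=CC(=O)OC(C)(C)O1 | starting material
12 | (R)-1-[3,5-bis(benzyloxy)phenyl]propan-2-yl 3-oxobutanoate | CC(=O)CC(=O)O[C@H](C)Cc1cc(OCc2ccccc2)cc(OCc2ccccc2)c1 | intermediate
13 | (R)-1-[3,5-bis(benzyloxy)phenyl]propan-2-yl (S)-3-hydroxybutanoate | C[C@H](O)CC(=O)O[C@H](C)Cc1cc(OCc2ccccc2)cc(OCc2ccccc2)c1 | intermediate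
14 | [3,5-bis(benzyloxy)phenyl]methanol | OCc1cc(OCc2ccccc2)cc(OCc2ccccc2)c1 | starting material
15 | [3,5-bis(benzyloxy)-2-bromophenyl]methanol | OCc1cc(OCc2ccccc2)cc(OCc2ccccc2)c1Br | intermediate
16 | {[3,5-bis(benzyloxy)-2-bromophenyl]methoxy}(tert-butyl)dimethylsilane | CC(C)(C)[Si](C)(C)OCc1cc(OCc2ccccc2)cc(OCc2ccccc2)c1Br | intermediate
17 | 2,4-bis(benzyloxy)-6-{[(tert-butyldimethylsilyl)oxy]methyl}phenyllithium | CC(C)(C)[Si](C)(C)OCc1cc(OCc2ccccc2)cc(OCc2ccccc2)c1[Li] | intermediate
18 | 2,4-bis(benzyloxy)-6-{[(tert-butyldimethylsilyl)oxy]methyl}benzoic acid | CC(C)(C)[Si](C)(C)OCc1cc(OCc2ccccc2)cc(OCc2ccccc2)c1C(=O)O | intermediate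
19 | (R)-4-{[(R)-1-(3,5-bis(benzyloxy)phenyl)propan-2-yl]oxy}-4-oxobutan-2-yl 2,4-bis(benzyloxy)-6-{[(tert-butyldimethylsilyl)oxy]methyl}benzoate | CC(C)(C)[Si](C)(C)OCc1cc(OCc2ccccc2)cc(OCc2ccccc2)c1C(=O)O[C@H](C)CC(=O)O[C@H](C)Cc1cc(OCc2ccccc2)cc(OCc2ccccc2)c1 | intermediate
20 | (R)-4-{[(R)-1-(3,5-bis(benzyloxy)phenyl)propan-2-yl]oxy}-4-oxobutan-2-yl 2,4-bis(benzyloxy)-6-(bromomethyl)benzoate | BrCc1cc(OCc2ccccc2)cc(OCc2ccccc2)c1C(=O)O[C@H](C)CC(=O)O[C@H](C)Cc1cc(OCc2ccccc2)cc(OCc2ccccc2)c1 | intermediate
21 | benzylic zinc bromide of 20 (ZnBr in place of Br) | Br[Zn]Cc1cc(OCc2ccccc2)cc(OCc2ccccc2)c1C(=O)O[C@H](C)CC(=O)O[C@H](C)Cc1cc(OCc2ccccc2)cc(OCc2ccccc2)c1 | intermediate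
22 | acetaldehyde | CC=O | starting material
23 | (R)-3-{[2,4-bis(benzyloxy)-6-methylbenzoyl]oxy}butanoyl bromide | Cc1cc(OCc2ccccc2)cc(OCc2ccccc2)c1C(=O)O[C@H](C)CC(=O)Br | intermediate
24 | 1-bromoethyl (R)-3-{[2,4-bis(benzyloxy)-6-methylbenzoyl]oxy}butanoate (both epimers at CHBr) | Cc1cc(OCc2ccccc2)cc(OCc2ccccc2)c1C(=O)O[C@H](C)CC(=O)OC(C)Br | intermediate
25 | hexa-O-benzyl hansforester A | Cc1cc(OCc2ccccc2)cc(OCc2ccccc2)c1C(=O)O[C@H](C)CC(=O)O[C@H](C)Cc1cc(OCc2ccccc2)cc(OCc2ccccc2)c1C(=O)O[C@H](C)CC(=O)O[C@H](C)Cc1cc(OCc2ccccc2)cc(OCc2ccccc2)c1 | intermediate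
26 | hansforester A | Cc1cc(O)cc(O)c1C(=O)O[C@H](C)CC(=O)O[C@H](C)Cc1cc(O)cc(O)c1C(=O)O[C@H](C)CC(=O)O[C@H](C)Cc1cc(O)cc(O)c1 | target

**Step count**
Total: 16 steps. Longest linear sequence: 8 steps (5, 6, 7, 11, 12, 13, 15, 16 from 7; equally 8, 9, 10, 11, 12, 13, 15, 16 from 14).

**Steps most likely to fail**

Step 15 (Proposed new method). What may go wrong: poor facial selectivity at the new carbinol carbon if a zinc-halide-promoted ionisation of the bromoethyl ester bypasses the catalyst; homocoupling of the benzylic partner; β-hydride loss from the α-acyloxyalkyl nickel species. The fallback uses known chemistry, sets out from 10 and comes back at 25; the ring B side chain then brings its stereocentre with it and the last bond made is an ester bond. 10 is silylated (TBSCl, imidazole) to the silyl ether F1. F1 is brominated with NBS at the ring position between the side chain and a benzyloxy group to the aryl bromide F2. F2 is converted with n-BuLi and then CO2 into the benzoic acid F3. F3 is esterified with 13 under Mitsunobu conditions (inversion) to the silyl-protected diester F4. F4 is desilylated with HF·pyridine to the secondary alcohol F5. F5 is acylated with acid 6 (EDC·HCl, DMAP, CH2Cl2) to give 25, which goes on to step 16.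

Step 11. What may go wrong: β-elimination of the activated β-hydroxy ester to the crotonate, or slow attack of the hindered carboxylate with incomplete inversion. The fallback sets out from 12 and 18 and comes back at 19; it acylates with retention instead of alkylating with inversion. 12 is hydrogenated with RuCl2[(R)-BINAP] to the (R)-3-hydroxybutanoate F6. 18 is converted under neutral conditions (1-chloro-N,N,2-trimethylprop-1-en-1-amine, CH2Cl2) into the acid chloride F7. F6 and F7 are joined with pyridine and DMAP (CH2Cl2, 40 °C) to give 19.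

Step 14. What may go wrong: loss of benzyl ethers through the hydrogen bromide that is formed, and hydrolysis of the acyl bromide or of the bromoethyl ester before use. The fallback sets out from 6 and comes back at 25; the acid acts as a nucleophile instead of being activated. 6 is O-alkylated with 1-chloroethyl chlorosulfate (NaHCO3, Bu4NHSO4, CH2Cl2/H2O) to the 1-chloroethyl ester F8, which should survive chromatography. F8 is used in place of 24 in step 15 to give 25.

**Further compounds**
F1 | step 15 | (R)-{[1-(3,5-bis(benzyloxy)phenyl)propan-2-yl]oxy}(tert-butyl)dimethylsilane | CC(C)(C)[Si](C)(C)O[C@H](C)Cc1cc(OCc2ccccc2)cc(OCc2ccccc2)c1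
F2 | step 15 | (R)-{[1-(3,5-bis(benzyloxy)-2-bromophenyl)propan-2-yl]oxy}(tert-butyl)dimethylsilane | CC(C)(C)[Si](C)(C)O[C@H](C)Cc1cc(OCc2ccccc2)cc(OCc2ccccc2)c1Br
F3 | step 15 | 2,4-bis(benzyloxy)-6-{(R)-2-[(tert-butyldimethylsilyl)oxy]propyl}benzoic acid | CC(C)(C)[Si](C)(C)O[C@H](C)Cc1cc(OCc2ccccc2)cc(OCc2ccccc2)c1C(=O)O
F4 | step 15 | (R)-4-{[(R)-1-(3,5-bis(benzyloxy)phenyl)propan-2-yl]oxy}-4-oxobutan-2-yl 2,4-bis(benzyloxy)-6-{(R)-2-[(tert-butyldimethylsilyl)oxy]propyl}benzoate | CC(C)(C)[Si](C)(C)O[C@H](C)Cc1cc(OCc2ccccc2)cc(OCc2ccccc2)c1C(=O)O[C@H](C)CC(=O)O[C@H](C)Cc1cc(OCc2ccccc2)cc(OCc2ccccc2)c1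
F5 | step 15 | (R)-4-{[(R)-1-(3,5-bis(benzyloxy)phenyl)propan-2-yl]oxy}-4-oxobutan-2-yl 2,4-bis(benzyloxy)-6-[(R)-2-hydroxypropyl]benzoate | O[C@H](C)Cc1cc(OCc2ccccc2)cc(OCc2ccccc2)c1C(=O)O[C@H](C)CC(=O)O[C@H](C)Cc1cc(OCc2ccccc2)cc(OCc2ccccc2)c1
F6 | step 11 | (R)-1-[3,5-bis(benzyloxy)phenyl]propan-2-yl (R)-3-hydroxybutanoate | C[C@@H](O)CC(=O)O[C@H](C)Cc1cc(OCc2ccccc2)cc(OCc2ccccc2)c1
F7 | step 11 | 2,4-bis(benzyloxy)-6-{[(tert-butyldimethylsilyl)oxy]methyl}benzoyl chloride | CC(C)(C)[Si](C)(C)OCc1cc(OCc2ccccc2)cc(OCc2ccccc2)c1C(=O)Cl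
F8 | step 14 | 1-chloroethyl (R)-3-{[2,4-bis(benzyloxy)-6-methylbenzoyl]oxy}butanoate (both epimers at CHCl) | Cc1cc(OCc2ccccc2)cc(OCc2ccccc2)c1C(=O)O[C@H](C)CC(=O)OC(C)Cl
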